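**Strategy**

Everything rests on opening the C3=C4 double bond of the pyran ring of the 1H-isochromene. That turns C3 into a methylene flanked by the ring oxygen O2 and the aroyl carbonyl, and C4 into a formyl group on the dimethoxybenzene ring, ortho to the C1 methylene. The key step exploits exactly this: a rhodium carbenoid from a 2,4-dimethoxyphenyl diazomethyl ketone inserts into the benzylic O–H of 2-(hydroxymethyl)-4,5-dimethoxybenzaldehyde (O2–C3), and the doubly activated C3 then condenses with the ortho formyl carbon (aldol addition, loss of water), joining both halves and closing the ring in one flask. The ring-closure precursor is an open-chain phenacyl 2-formylbenzyl ether.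

Key step: step 3

Assumption: compound 4 is written and used as the open hydroxy aldehyde; it equilibrates with its cyclic lactol (5,6-dimethoxy-1,3-dihydro-2-benzofuran-1-ol), and the route relies on the open tautomer reacting at its primary O–H.

**Route**

Step 1
Reactants: 1 (2-bromo-4,5-dimethoxyphenyl)methanol
Product: 4 2-(hydroxymethyl)-4,5-dimethoxybenzaldehyde, via dilithio species 2 (not isolated), via hemiaminal alkoxide 3 (not isolated)
Conditions: n-BuLi (2.2 equiv), THF, −78 °C; DMF, −78 °C → rt; H2O
Reagents that add atoms: N,N-dimethylformamide, CN(C)C=O (formyl carbon and oxygen); n-butyllithium, [Li]CCCC (lithium of 2 and 3 only)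
Why: The first equivalent of n-BuLi deprotonates the hydroxyl and the second effects bromine–lithium exchange to give 2, whose aryllithium adds to DMF (Bouveault formylation) to give the hemiaminal alkoxide 3, which should release the aldehyde only on aqueous quench; the hemiaminal stereocentre of 3 is racemic and is lost on hydrolysis.

Step 2
Reactants: 5 2,4-dimethoxybenzoyl chloride
Product: 6 2-diazo-1-(2,4-dimethoxyphenyl)ethan-1-one
Conditions: TMSCHN2 (2 M in hexanes, 2 equiv), THF/MeCN 1:1, 0 °C → rt; concentrate, SiO2
Reagents that add atoms: (trimethylsilyl)diazomethane, C[Si](C)(C)C=[N+]=[N-]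
Why: The diazo carbon of TMSCHN2 is acylated by the acid chloride and the displaced chloride removes the silyl group from the acyl diazonium ion (diazo ketone synthesis of the Arndt–Eistert type), which should give the acceptor diazo ketone without free HCl; no stereocentre is formed.

Step 3
Reactants: 4 2-(hydroxymethyl)-4,5-dimethoxybenzaldehyde; 6 2-diazo-1-(2,4-dimethoxyphenyl)ethan-1-one
Product: 9 (2,4-dimethoxyphenyl)(6,7-dimethoxy-1H-isochromen-3-yl)methanone, via keto aldehyde 7 (not isolated), via aldol adduct 8 (not isolated)
Conditions: Rh2(OAc)4 (1 mol %), CH2Cl2, rt, 6 added slowly to 4 (1.3 equiv); then DBU (1.5 equiv), 40 °C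
Reagents that add atoms: none
Why: Rh2(OAc)4 converts 6 into an electrophilic rhodium carbenoid that is captured by the primary benzylic hydroxyl of 4 as an oxonium ylide, which either shifts a proton to give keto aldehyde 7 or adds directly to the ortho formyl group; DBU then drives all material through aldol adduct 8 and E1cB loss of water to the arene-conjugated enone 9. The closest known reaction types are the Rh(II)-catalysed O–H insertion of α-diazo ketones into alcohols (with aldol-type trapping of the oxonium ylide) and the Rap–Stoermer-type intramolecular aldol condensation of an α-oxy ketone onto an ortho formyl group. The pyran ring closes by a 6-(enolexo)-exo-trig aldol addition of C3 to the formyl carbon C4. The two stereocentres of 8 (C3 and C4) form without control and are both erased by the dehydration, so the step has no stereochemical demand. It needs chemoselective capture of the carbenoid by the benzylic O–H rather than by the formyl oxygen or the ortho methoxy oxygen of 6: O–H insertion should be the fastest of these processes, 4 is kept in excess while 6 is added slowly, and the five-membered aryl methyl oxonium ylide has no group able to migrate and should revert to the carbenoid. The aldol has no regiochemical alternative, because C3 is the only enolisable carbon and the aldehyde carries no α-hydrogen.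

**Compound list**

1 | (2-bromo-4,5-dimethoxyphenyl)methanol | OCc1cc(OC)c(OC)cc1Br | starting material
2 | lithium (2-lithio-4,5-dimethoxyphenyl)methanolate | [Li]OCc1cc(OC)c(OC)cc1[Li] | intermediate
3 | dilithium salt of [2-[(dimethylamino)(hydroxy)methyl]-4,5-dimethoxyphenyl]methanol (racemic hemiaminal alkoxide) | [Li]OCc1cc(OC)c(OC)cc1C(O[Li])N(C)C | intermediate
4 | 2-(hydroxymethyl)-4,5-dimethoxybenzaldehyde | O=Cc1cc(OC)c(OC)cc1CO | intermediate
5 | 2,4-dimethoxybenzoyl chloride | COc1ccc(C(Cl)=O)c(OC)c1 | starting material
6 | 2-diazo-1-(2,4-dimethoxyphenyl)ethan-1-one | COc1ccc(C(=O)C=[N+]=[N-])c(OC)c1 | intermediate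
7 | 2-{[2-(2,4-dimethoxyphenyl)-2-oxoethoxy]methyl}-4,5-dimethoxybenzaldehyde | COc1ccc(C(=O)COCc2cc(OC)c(OC)cc2C=O)c(OC)c1 | intermediate
8 | (2,4-dimethoxyphenyl)(4-hydroxy-6,7-dimethoxy-3,4-dihydro-1H-isochromen-3-yl)methanone (mixture of racemic diastereomers) | COc1ccc(C(=O)C2OCc3cc(OC)c(OC)cc3C2O)c(OC)c1 | intermediate
9 | (2,4-dimethoxyphenyl)(6,7-dimethoxy-1H-isochromen-3-yl)methanone (no stereocentre) | COc1ccc(C(=O)C2=Cc3cc(OC)c(OC)cc3CO2)c(OC)c1 | target

**Step count**

Total steps: 3. Longest linear sequence: 2 steps (1 → 4 → 9, or 5 → 6 → 9).

**Steps most likely to fail**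

1. Step 3. The carbenoid may be diverted in three ways: insertion into the hemiacetal O–H of the lactol tautomer of 4, capture by the ortho methoxy oxygen followed by demethylation to a benzofuranone, or carbonyl ylide formation at the formyl oxygen. Dehydration of the aldol adduct may also stall. The fallback avoids the carbenoid and the free hydroxy aldehyde altogether and sets out from 1. Alkylation of its sodium alkoxide (NaH, THF, 0 °C) with 2-chloro-N-methoxy-N-methylacetamide should give 2-[(2-bromo-4,5-dimethoxyphenyl)methoxy]-N-methoxy-N-methylacetamide F1. Addition of 2,4-dimethoxyphenylmagnesium bromide (THF, 0 °C, 1 M HCl quench) should stop at the ketone 2-[(2-bromo-4,5-dimethoxyphenyl)methoxy]-1-(2,4-dimethoxyphenyl)ethan-1-one F2. Palladium-catalysed reductive carbonylation of the aryl bromide (PdCl2(PPh3)2, CO 1 atm, HCO2Na, DMF, 100 °C) then installs the formyl group. The fallback comes back to the route at 7, which is closed to 9 with DBU as in the second stage of step 3.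

2. Step 1. Halogen–lithium exchange on the lithium alkoxide may be incomplete, the aryllithium may be protonated or butylated by the butyl bromide formed, and the product may self-acetalise during work-up. The fallback sets out from 1 and uses no organolithium. Palladium-catalysed carbonylative lactonisation (Pd(OAc)2, dppp, CO 1 atm, K2CO3, DMF, 100 °C) should give 5,6-dimethoxy-2-benzofuran-1(3H)-one F3. Half-reduction with DIBAL-H (CH2Cl2, −78 °C, Rochelle salt work-up) should give 5,6-dimethoxy-1,3-dihydro-2-benzofuran-1-ol F4, the ring tautomer of the hydroxy aldehyde. The fallback comes back to the route at 4.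

3. Step 2. Acylation of TMSCHN2 by the hindered, electron-rich acid chloride may be slow, and any HCl formed may destroy the diazo ketone by loss of nitrogen and chloride capture. The fallback sets out from 5 and replaces the diazo compound by a bench-stable carbene surrogate. Acylation of dimethylsulfoxonium methylide (Me3S(O)I, KOtBu, THF, reflux, then 5 at 0 °C) should give the sulfoxonium ylide 1-(2,4-dimethoxyphenyl)-2-[dimethyl(oxo)-λ6-sulfanylidene]ethan-1-one F5. Iridium-catalysed O–H insertion of F5 into 4 ([Ir(cod)Cl]2, 1,2-dichloroethane, 70 °C) should then give the keto aldehyde. The fallback comes back to the route at 7, which is closed to 9 with DBU.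

**Further compounds**

F1 | step 3 | 2-[(2-bromo-4,5-dimethoxyphenyl)methoxy]-N-methoxy-N-methylacetamide | CON(C)C(=O)COCc1cc(OC)c(OC)cc1Br
F2 | step 3 | 2-[(2-bromo-4,5-dimethoxyphenyl)methoxy]-1-(2,4-dimethoxyphenyl)ethan-1-one | COc1ccc(C(=O)COCc2cc(OC)c(OC)cc2Br)c(OC)c1
F3 | step 1 | 5,6-dimethoxy-2-benzofuran-1(3H)-one | O=C1OCc2cc(OC)c(OC)cc21
F4 | step 1 | 5,6-dimethoxy-1,3-dihydro-2-benzofuran-1-ol (racemic) | OC1OCc2cc(OC)c(OC)cc21
F5 | step 2 | 1-(2,4-dimethoxyphenyl)-2-[dimethyl(oxo)-λ6-sulfanylidene]ethan-1-one | COc1ccc(C(=O)C=S(C)(C)=O)c(OC)c1
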